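**Plan**

1. Numbering: chain C1 (carbinol carbon on ring B) to C14 (CH2 on ring A). Ring A is the 1-aryloxy-3-hydroxy-5-alkyl ring and ring B the 3,5-dihydroxy-4-aryloxyphenyl ring. The macrocycle is 22-membered.
2. Retrosynthetic cuts, in order: (a) ring A C5–C14 (aryl–CH2), the ring-closing bond, traced back to an aryl bromide and an ω-carboxylic acid that loses CO2; (b) the C8=C9 Z-alkene (Wittig); (c) C1–C2 (Grignard); (d) the ring A carbon–oxygen bond of the diaryl ether (Ullmann).
3. Enabling feature: C5 of ring A is meta to both ring A oxygens, so electrophilic substitution cannot reach it, but it is well served as a C–Br site for nickel. Its neighbour C14 is an unbranched CH2, the α-carbon of a plain carboxylic acid, so CO2 is a traceless activating group for a primary radical exactly there.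
4. Forward order: rings A and B are joined first as the diaryl ether; methyl ethers are exchanged for silyl ethers; C2–C8 come by Grignard addition and C9–C15 by Wittig olefination; the only ring-forming step is the nickel-electrocatalytic decarboxylative aryl–alkyl coupling; fluoride then frees the four hydroxyls.
5. Stereochemistry: C1 (R) from ruthenium-catalysed asymmetric transfer hydrogenation of the aryl ketone; the Z-alkene from a salt-free Wittig reaction of a non-stabilised ylide. Both are set before ring closure and not touched afterwards.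

Key step: step 10

Remark: 2 and 13 are taken as catalogue compounds. Ar* = 4-[3-bromo-5-(triisopropylsilyloxy)phenoxy]-3,5-bis(triisopropylsilyloxy)phenyl; TIPS = triisopropylsilyl; TBS = tert-butyldimethylsilyl.

**Step 1**
Reactants: 1 syringaldehyde (4-hydroxy-3,5-dimethoxybenzaldehyde); 2 1-bromo-3-iodo-5-methoxybenzene
Product: 3 4-(3-bromo-5-methoxyphenoxy)-3,5-dimethoxybenzaldehyde
Conditions: CuI (10 mol %), picolinic acid (20 mol %), K3PO4 (2 equiv), DMSO, 80 °C; 2 in slight excess
Reagents that add atoms: none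
Why: Copper-catalysed Ullmann diaryl ether synthesis with picolinic acid as ligand accepts di-ortho-substituted phenols, and the C–I bond of 2 should react well before its C–Br bond, which is kept for step 10.

**Step 2**
Reactants: 3 4-(3-bromo-5-methoxyphenoxy)-3,5-dimethoxybenzaldehyde
Product: 4 4-(3-bromo-5-hydroxyphenoxy)-3,5-dihydroxybenzaldehyde
Conditions: BBr3 (5 equiv), CH2Cl2, −78 °C to rt; then H2O
Reagents that add atoms: none
Why: BBr3 demethylation of aryl methyl ethers is carried out here because nothing acid-labile is yet present (aldehyde, diaryl ether and aryl bromide are inert), so that fluoride-labile groups can take the place of the methyl groups.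

**Step 3**
Reactants: 4 4-(3-bromo-5-hydroxyphenoxy)-3,5-dihydroxybenzaldehyde
Product: 5 4-[3-bromo-5-(triisopropylsilyloxy)phenoxy]-3,5-bis(triisopropylsilyloxy)benzaldehyde (Ar*–CHO)
Conditions: iPr3SiCl (3.6 equiv), imidazole (8 equiv), DMAP (cat.), DMF, rt to 40 °C
Reagents that add atoms: chlorotriisopropylsilane, CC(C)[Si](Cl)(C(C)C)C(C)C
Why: Standard imidazole-mediated silylation of phenols should give triisopropylsilyl ethers that withstand the organometallic, olefination and reductive steps and leave with fluoride at the end.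

**Step 4**
Reactants: 5 Ar*–CHO; 6 8-bromooct-1-ene
Product: 8 rac-1-Ar*-non-8-en-1-ol, via oct-7-enylmagnesium bromide 7 (not isolated)
Conditions: 6, Mg turnings, THF, rt; then 5, THF, −78 to 0 °C; aqueous work-up
Reagents that add atoms: none
Why: Grignard 1,2-addition to the aldehyde forms C1–C2 and brings C2–C8 plus one sacrificial terminal carbon, the aryl bromide being inert to an alkylmagnesium halide at low temperature; the racemic centre is erased in step 5.

**Step 5**
Reactants: 8 rac-1-Ar*-non-8-en-1-ol
Product: 9 1-Ar*-non-8-en-1-one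
Conditions: Dess–Martin periodinane (1.3 equiv), CH2Cl2, 0 °C to rt
Reagents that add atoms: none
Why: Dess–Martin oxidation of the benzylic alcohol should give the aryl ketone under near-neutral conditions that leave the terminal alkene, the aryl bromide and the silyl ethers untouched.

**Step 6**
Reactants: 9 1-Ar*-non-8-en-1-one
Product: 10 (R)-1-Ar*-non-8-en-1-ol
Conditions: RuCl[(R,R)-TsDPEN](p-cymene) (2 mol %), HCO2H/Et3N (5:2), CH2Cl2, 30 °C
Reagents that add atoms: none
Why: Noyori asymmetric transfer hydrogenation of an aryl n-alkyl ketone: the (R,R)-configured ruthenium hydride should deliver hydride to the Si face through the outer-sphere transition state organised by the CH/π contact with ring B, setting C1 as R, and the alkene and aryl bromide are not reduced.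

**Step 7**
Reactants: 10 (R)-1-Ar*-non-8-en-1-ol
Product: 11 tert-butyl{[(1R)-1-Ar*-non-8-en-1-yl]oxy}dimethylsilane
Conditions: tBuMe2SiCl (1.5 equiv), imidazole (3 equiv), DMF, rt to 40 °C
Reagents that add atoms: tert-butylchlorodimethylsilane, CC(C)(C)[Si](C)(C)Cl
Why: Standard silylation masks the secondary benzylic alcohol against the ylide and the carbodiimide activation to come, without touching the configuration at C1.

**Step 8**
Reactants: 11 tert-butyl{[(1R)-1-Ar*-non-8-en-1-yl]oxy}dimethylsilane
Product: 12 (8R)-8-Ar*-8-(tert-butyldimethylsilyloxy)octanal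
Conditions: OsO4 (2 mol %), NaIO4 (4 equiv), 2,6-lutidine (2 equiv), dioxane/H2O (3:1), rt
Reagents that add atoms: osmium tetroxide, O=[Os](=O)(=O)=O (catalytic carrier of the oxygen); sodium periodate, [Na+].[O-]I(=O)(=O)=O (terminal oxidant)
Why: Lemieux–Johnson oxidative cleavage turns the only alkene present into the C8 aldehyde and, unlike ozone, should spare the electron-rich aryl ethers.

**Step 9**
Reactants: 12 (8R)-8-Ar*-8-(tert-butyldimethylsilyloxy)octanal; 13 (6-carboxyhexyl)triphenylphosphonium bromide
Product: 15 (7Z,15R)-15-Ar*-15-(tert-butyldimethylsilyloxy)pentadec-7-enoic acid, via sodium 7-(triphenylphosphoranylidene)heptanoate 14 (not isolated)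
Conditions: 13 (2.2 equiv), NaN(SiMe3)2 (4.4 equiv), THF, 0 °C; then 12, −78 °C to rt; aq. HCl to pH 4
Reagents that add atoms: none
Why: The salt-free Wittig reaction of a non-stabilised ylide should form the cis-oxaphosphetane under kinetic control and hence the Z-alkene, and it delivers C9–C14 together with the carboxyl carbon in one operation.

**Step 10**
Reactants: 15 (7Z,15R)-15-Ar*-15-(tert-butyldimethylsilyloxy)pentadec-7-enoic acid
Product: 17 tetrasilyl ether of the target macrocycle (ring A O-TIPS; ring B bis-O-TIPS; C1 O-TBS; C1 R; C8=C9 Z), via N-acyloxyphthalimide ester 16 (not isolated)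
Conditions: N-hydroxyphthalimide (1.1 equiv), N,N'-diisopropylcarbodiimide (1.1 equiv), DMAP (5 mol %), CH2Cl2, rt, then solvent switch to NMP; this solution added by syringe pump over 12 h (final 2 mM) to NiCl2·6H2O (50 mol %), 2,2'-bipyridine (60 mol %), AgNO3 (30 mol %), LiCl, NMP, undivided cell, Mg anode, reticulated vitreous carbon cathode, constant current, rt
Reagents that add atoms: none
Why: Proposed new method: the acid is converted in the flask into its N-acyloxyphthalimide 16; cathodically formed zerovalent nickel–bipyridine inserts into the C–Br bond of ring A, single-electron reduction of the ester (by low-valent nickel or at the silver-coated cathode) expels phthalimide anion and CO2 to leave the primary radical at C14, and capture of this radical by the arylnickel on the same molecule gives a trivalent aryl(alkyl)nickel that reductively eliminates the ring A C5–C14 bond. The closest known reaction type is the intermolecular nickel-electrocatalytic decarboxylative arylation of primary redox-active esters with aryl bromides (a reductive aryl–alkyl cross-electrophile coupling); what is new is its use to close a large ring. The one ring formed is the 22-membered meta,para-cyclophane, closed end to end through a 23-membered nickelacycle that the flexible chain and the diaryl ether hinge should reach without strain. No stereocenter is formed, and the C14 radical is neither allylic nor near C1, so the R centre and the Z-alkene should pass unchanged. The step needs ring closure to win over chain growth and over loss of the radical by hydrogen abstraction or 6-exo addition to C8=C9: slow addition keeps the substrate far below the nickel concentration, so that ring A is already metalated when its radical is born, and the alkene lies five bonds from C14, where radical addition is slow. The C–Br carbon, meta to two oxygens, is electron-poor enough for fast oxidative addition, while the aryl–oxygen bonds and silyl ethers should stay inert at this potential.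

**Step 11**
Reactants: 17 tetrasilyl ether of the target macrocycle
Product: 18 CNP0316989.2, (4R,11Z)-2-oxa-1(1,3),3(1,4)-dibenzenacycloheptadecaphan-11-ene-1^5,3^2,3^6,4-tetrol
Conditions: Bu4NF (6 equiv), AcOH (6 equiv), THF, 0 °C to rt
Reagents that add atoms: none
Why: Buffered fluoride desilylation should cleave the three aryl silyl ethers and the benzylic silyl ether under near-neutral conditions that neither ionise the benzylic alcohol nor isomerise the Z-alkene.

**Compound list**

1 | syringaldehyde (4-hydroxy-3,5-dimethoxybenzaldehyde) | COc1cc(C=O)cc(OC)c1O | starting material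
2 | 1-bromo-3-iodo-5-methoxybenzene | COc1cc(Br)cc(I)c1 | starting material
3 | 4-(3-bromo-5-methoxyphenoxy)-3,5-dimethoxybenzaldehyde | COc1cc(Br)cc(Oc2c(OC)cc(C=O)cc2OC)c1 | intermediate
4 | 4-(3-bromo-5-hydroxyphenoxy)-3,5-dihydroxybenzaldehyde | Oc1cc(Br)cc(Oc2c(O)cc(C=O)cc2O)c1 | intermediate
5 | 4-[3-bromo-5-(triisopropylsilyloxy)phenoxy]-3,5-bis(triisopropylsilyloxy)benzaldehyde | O=Cc1cc(O[Si](C(C)C)(C(C)C)C(C)C)c(Oc2cc(Br)cc(O[Si](C(C)C)(C(C)C)C(C)C)c2)c(O[Si](C(C)C)(C(C)C)C(C)C)c1 | intermediate
6 | 8-bromooct-1-ene | C=CCCCCCCBr | starting material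
7 | oct-7-enylmagnesium bromide (not isolated) | C=CCCCCCC[Mg]Br | intermediate
8 | rac-1-Ar*-non-8-en-1-ol | C=CCCCCCCC(O)c1cc(O[Si](C(C)C)(C(C)C)C(C)C)c(Oc2cc(Br)cc(O[Si](C(C)C)(C(C)C)C(C)C)c2)c(O[Si](C(C)C)(C(C)C)C(C)C)c1 | intermediate
9 | 1-Ar*-non-8-en-1-one | C=CCCCCCCC(=O)c1cc(O[Si](C(C)C)(C(C)C)C(C)C)c(Oc2cc(Br)cc(O[Si](C(C)C)(C(C)C)C(C)C)c2)c(O[Si](C(C)C)(C(C)C)C(C)C)c1 | intermediate
10 | (R)-1-Ar*-non-8-en-1-ol | C=CCCCCCC[C@@H](O)c1cc(O[Si](C(C)C)(C(C)C)C(C)C)c(Oc2cc(Br)cc(O[Si](C(C)C)(C(C)C)C(C)C)c2)c(O[Si](C(C)C)(C(C)C)C(C)C)c1 | intermediate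
11 | tert-butyl{[(1R)-1-Ar*-non-8-en-1-yl]oxy}dimethylsilane | C=CCCCCCC[C@@H](O[Si](C)(C)C(C)(C)C)c1cc(O[Si](C(C)C)(C(C)C)C(C)C)c(Oc2cc(Br)cc(O[Si](C(C)C)(C(C)C)C(C)C)c2)c(O[Si](C(C)C)(C(C)C)C(C)C)c1 | intermediate
12 | (8R)-8-Ar*-8-(tert-butyldimethylsilyloxy)octanal | O=CCCCCCC[C@@H](O[Si](C)(C)C(C)(C)C)c1cc(O[Si](C(C)C)(C(C)C)C(C)C)c(Oc2cc(Br)cc(O[Si](C(C)C)(C(C)C)C(C)C)c2)c(O[Si](C(C)C)(C(C)C)C(C)C)c1 | intermediate
13 | (6-carboxyhexyl)triphenylphosphonium bromide | OC(=O)CCCCCC[P+](c1ccccc1)(c1ccccc1)c1ccccc1.[Br-] | starting material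
14 | sodium 7-(triphenylphosphoranylidene)heptanoate (not isolated) | [Na+].[O-]C(=O)CCCCCC=P(c1ccccc1)(c1ccccc1)c1ccccc1 | intermediate
15 | (7Z,15R)-15-Ar*-15-(tert-butyldimethylsilyloxy)pentadec-7-enoic acid | OC(=O)CCCCC/C=C\CCCCCC[C@@H](O[Si](C)(C)C(C)(C)C)c1cc(O[Si](C(C)C)(C(C)C)C(C)C)c(Oc2cc(Br)cc(O[Si](C(C)C)(C(C)C)C(C)C)c2)c(O[Si](C(C)C)(C(C)C)C(C)C)c1 | intermediate
16 | 1,3-dioxoisoindolin-2-yl ester of 15 (not isolated) | O=C1c2ccccc2C(=O)N1OC(=O)CCCCC/C=C\CCCCCC[C@@H](O[Si](C)(C)C(C)(C)C)c1cc(O[Si](C(C)C)(C(C)C)C(C)C)c(Oc2cc(Br)cc(O[Si](C(C)C)(C(C)C)C(C)C)c2)c(O[Si](C(C)C)(C(C)C)C(C)C)c1 | intermediate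
17 | tetrasilyl ether of the target macrocycle (ring A O-TIPS, ring B bis-O-TIPS, C1 O-TBS; R, Z) | CC(C)[Si](C(C)C)(C(C)C)Oc1cc2cc(c1)Oc1c(O[Si](C(C)C)(C(C)C)C(C)C)cc(cc1O[Si](C(C)C)(C(C)C)C(C)C)[C@H](O[Si](C)(C)C(C)(C)C)CCCCCC/C=C\CCCCC2 | intermediate
18 | CNP0316989.2, (4R,11Z)-2-oxa-1(1,3),3(1,4)-dibenzenacycloheptadecaphan-11-ene-1^5,3^2,3^6,4-tetrol | Oc1cc2cc(c1)Oc1c(O)cc(cc1O)[C@H](O)CCCCCC/C=C\CCCCC2 | target

**Step count**

Total steps: 11. Longest linear sequence: 11 steps (1 to 18).

**Steps most likely to fail**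

1. Step 10 (Proposed new method). What may go wrong:
   - chain growth instead of ring closure, when the C14 radical is born on a molecule whose ring A has not yet been metalated;
   - loss of the radical by hydrogen abstraction from the solvent, by a 1,5-hydrogen shift or by 6-exo addition to C8=C9;
   - reductive debromination of ring A.

   Fallback, known two-electron chemistry without a free radical: it sets out from aldehyde 12. Wittig olefination with the ylide from hex-5-enyltriphenylphosphonium bromide (NaN(SiMe3)2, THF, −78 °C to rt) should give tert-butyl{[(1R,8Z)-1-Ar*-tetradeca-8,13-dien-1-yl]oxy}dimethylsilane F1. 9-BBN (1.1 equiv, THF, 0 °C to rt) should add only to the terminal C13=C14 bond and give the B-alkyl-9-borabicyclo[3.3.1]nonane F2, which is not isolated. Slow addition of it to Pd(dppf)Cl2, AsPh3 and aqueous K3PO4 in THF/DMF at 50 °C should close the same ring A–C14 bond by intramolecular B-alkyl Suzuki–Miyaura coupling. The fallback returns to the route at 17.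

2. Step 1. What may go wrong: slow C–O coupling of the di-ortho-substituted, electron-poor phenoxide, so that reaction at the C–Br bond and reductive dehalogenation of 2 begin to compete.

   Fallback: it sets out from 2. Oxidation with mCPBA and TsOH·H2O in MeCN in the presence of 1,3,5-trimethoxybenzene should give (3-bromo-5-methoxyphenyl)(2,4,6-trimethoxyphenyl)iodonium tosylate F3. The phenoxide of 1 (K2CO3, MeCN or toluene, 50–80 °C) should then be arylated without a metal, by ligand coupling at the trivalent iodine, the electron-rich trimethoxyphenyl group staying behind as the non-transferred ligand. The fallback returns to the route at 3.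

3. Step 9. What may go wrong: erosion of the Z-selectivity through equilibration of the oxaphosphetane and betaine intermediates, and incomplete conversion of the poorly soluble carboxylate ylide. The E-isomer could not be removed after ring closure.

   Fallback: it sets out from 12. Colvin homologation (Me3SiCHN2 lithiated beforehand with n-BuLi, THF, −78 to 0 °C) should give tert-butyl{[(1R)-1-Ar*-non-8-yn-1-yl]oxy}dimethylsilane F4. Deprotonation of the alkyne with LDA (1 equiv, −78 °C) and alkylation with lithium 6-bromohexanoate (THF/DMPU, 0 °C to rt) should give (15R)-15-Ar*-15-(tert-butyldimethylsilyloxy)pentadec-7-ynoic acid F5. Semi-hydrogenation (H2, Pd/CaCO3 poisoned with Pb(OAc)2, quinoline, EtOAc) then fixes the Z geometry. The fallback returns to the route at 15.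

**Further compounds**

F1 | step 10 | tert-butyl{[(1R,8Z)-1-Ar*-tetradeca-8,13-dien-1-yl]oxy}dimethylsilane | C=CCCC/C=C\CCCCCC[C@@H](O[Si](C)(C)C(C)(C)C)c1cc(O[Si](C(C)C)(C(C)C)C(C)C)c(Oc2cc(Br)cc(O[Si](C(C)C)(C(C)C)C(C)C)c2)c(O[Si](C(C)C)(C(C)C)C(C)C)c1
F2 | step 10 | 9-[(6Z,14R)-14-Ar*-14-(tert-butyldimethylsilyloxy)tetradec-6-en-1-yl]-9-borabicyclo[3.3.1]nonane | C(CCCC/C=C\CCCCCC[C@@H](O[Si](C)(C)C(C)(C)C)c1cc(O[Si](C(C)C)(C(C)C)C(C)C)c(Oc2cc(Br)cc(O[Si](C(C)C)(C(C)C)C(C)C)c2)c(O[Si](C(C)C)(C(C)C)C(C)C)c1)B1C2CCCC1CCC2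
F3 | step 1 | (3-bromo-5-methoxyphenyl)(2,4,6-trimethoxyphenyl)iodonium 4-methylbenzenesulfonate | COc1cc(Br)cc([I+]c2c(OC)cc(OC)cc2OC)c1.Cc1ccc(S(=O)(=O)[O-])cc1
F4 | step 9 | tert-butyl{[(1R)-1-Ar*-non-8-yn-1-yl]oxy}dimethylsilane | C#CCCCCCC[C@@H](O[Si](C)(C)C(C)(C)C)c1cc(O[Si](C(C)C)(C(C)C)C(C)C)c(Oc2cc(Br)cc(O[Si](C(C)C)(C(C)C)C(C)C)c2)c(O[Si](C(C)C)(C(C)C)C(C)C)c1
F5 | step 9 | (15R)-15-Ar*-15-(tert-butyldimethylsilyloxy)pentadec-7-ynoic acid | OC(=O)CCCCCC#CCCCCCC[C@@H](O[Si](C)(C)C(C)(C)C)c1cc(O[Si](C(C)C)(C(C)C)C(C)C)c(Oc2cc(Br)cc(O[Si](C(C)C)(C(C)C)C(C)C)c2)c(O[Si](C(C)C)(C(C)C)C(C)C)c1
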